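**Retrosynthetic overview**

- Ring A has its ester carbonyl on C1, flanked by the C2 oxygen and the C6 pentyl chain, with the second oxygen on C4 para to C1. A 4-alkoxy-6-pentyl-2-pyrone-5-carboxylate supplies ring A C1, C2, C3, C6 (from pyrone C5, C4, C3, C6), and a ketene acetal supplies ring A C4 and C5, after loss of CO2 and one alcohol.
- Disconnections, backwards: global O-debenzylation; ring A by pyrone/ketene acetal cycloaddition, decarboxylation and aromatization; benzylation of pyrone O4; pyrone ring from an aryl 3-oxooctanoate and malonyl dichloride; depside ester C–O bond from hexanoylketene and the ring B phenol.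
- Ring order: ring B is bought as divarinol, carboxylated and protected so that only O4' is free; the pyrone is then built around the finished depside ester; ring A is formed last from the pyrone.

Key step: step 12

Assumption: the target is achiral, so no stereocontrol is needed; divarinol, 2-bromo-1,1-diethoxyethane and methyl magnesium carbonate (solution in DMF) are taken as purchasable.

**Route**

Step 1
Reactants: 1 divarinol (5-propylbenzene-1,3-diol)
Product: 2 2,4-dihydroxy-6-propylbenzoic acid (divaric acid)
Conditions: MeOMgOCO2Me (2 M in DMF), 120 °C; then cold 2 M HCl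
Reagents that add atoms: methyl magnesium carbonate, COC(=O)O[Mg]OC
Why: Kolbe-Schmitt-type ortho-carboxylation through a magnesium phenoxide chelate, which should deliver CO2 to the ring carbon that is ortho to one hydroxyl and para to the other; cold acidification avoids decarboxylation of the salicylic-type acid.

Step 2
Reactants: 2 2,4-dihydroxy-6-propylbenzoic acid
Product: 3 benzyl 2,4-dihydroxy-6-propylbenzoate
Conditions: BnBr (1.05 equiv), KHCO3, DMF, rt
Reagents that add atoms: benzyl bromide, BrCc1ccccc1
Why: SN2 alkylation of the carboxylate; hydrogen carbonate deprotonates only the acid and leaves both phenols untouched.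

Step 3
Reactants: 3 benzyl 2,4-dihydroxy-6-propylbenzoate
Product: 4 benzyl 4-(allyloxy)-2-hydroxy-6-propylbenzoate
Conditions: allyl bromide (1.05 equiv), K2CO3, acetone, rt
Reagents that add atoms: allyl bromide, C=CCBr
Why: Williamson etherification, selective for the 4-hydroxyl because the 2-hydroxyl is tied in a hydrogen bond to the ester carbonyl and is less acidic and less nucleophilic.

Step 4
Reactants: 4 benzyl 4-(allyloxy)-2-hydroxy-6-propylbenzoate
Product: 5 benzyl 4-(allyloxy)-2-(benzyloxy)-6-propylbenzoate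
Conditions: BnBr, K2CO3, DMF, 60 °C
Reagents that add atoms: benzyl bromide, BrCc1ccccc1
Why: Williamson etherification of the remaining chelated phenol under more forcing conditions; the allyl ether and benzyl ester are stable to carbonate in DMF.

Step 5
Reactants: 5 benzyl 4-(allyloxy)-2-(benzyloxy)-6-propylbenzoate
Product: 6 benzyl 2-(benzyloxy)-4-hydroxy-6-propylbenzoate
Conditions: Pd(PPh3)4 (cat.), morpholine, THF, rt
Reagents that add atoms: none
Why: Tsuji-Trost deallylation, in which zerovalent palladium ionizes the aryl allyl ether to a pi-allyl complex that morpholine captures; benzyl ether and benzyl ester do not react.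

Step 6
Reactants: 7 Meldrum's acid (2,2-dimethyl-1,3-dioxane-4,6-dione); 8 hexanoyl chloride
Product: 9 5-(1-hydroxyhexylidene)-2,2-dimethyl-1,3-dioxane-4,6-dione (hexanoyl Meldrum's acid)
Conditions: pyridine (2 equiv), CH2Cl2, 0 °C to rt; dilute HCl wash
Reagents that add atoms: none
Why: C-acylation of the acidic methylene of Meldrum's acid by the acid chloride, giving the stable enol form of the acyl derivative.

Step 7
Reactants: 9 hexanoyl Meldrum's acid; 6 benzyl 2-(benzyloxy)-4-hydroxy-6-propylbenzoate
Product: 11 3-(benzyloxy)-4-[(benzyloxy)carbonyl]-5-propylphenyl 3-oxooctanoate, via hexanoylketene 10 (not isolated)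
Conditions: PhMe, reflux
Reagents that add atoms: none
Why: Thermolysis of the acyl Meldrum's acid (retro-(4+2) loss of acetone and CO2) gives the acylketene, which is trapped by the only free, unhindered hydroxyl of 6 to form the depside ester as a beta-keto ester.

Step 8
Reactants: 11 aryl 3-oxooctanoate; 12 malonyl dichloride
Product: 14 3-(benzyloxy)-4-[(benzyloxy)carbonyl]-5-propylphenyl 4-hydroxy-2-oxo-6-pentyl-2H-pyran-5-carboxylate, via C-malonylated acid chloride 13 (not isolated)
Conditions: 12 (1.05 equiv), CH2Cl2, rt to 40 °C, no base, N2 sweep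
Reagents that add atoms: none
Why: Known condensation of beta-keto esters with malonyl dichloride to 4-hydroxy-2-pyrone-5-carboxylates: C-acylation of the active methylene, then six-membered lactonization of the hexanoyl enol oxygen onto the second acid chloride.

Step 9
Reactants: 14 4-hydroxy-2-pyrone ester
Product: 15 3-(benzyloxy)-4-[(benzyloxy)carbonyl]-5-propylphenyl 4-(benzyloxy)-2-oxo-6-pentyl-2H-pyran-5-carboxylate
Conditions: BnOH, PPh3, DIAD, THF, 0 °C to rt
Reagents that add atoms: benzyl alcohol, OCc1ccccc1
Why: Mitsunobu etherification; the vinylogous acid is a good pronucleophile, and 4-hydroxy-2-pyrones are alkylated at O4 under these neutral conditions, which also spare the aryl ester.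

Step 10
Reactants: 16 2-bromo-1,1-diethoxyethane
Product: 17 2-bromo-1,1-bis(benzyloxy)ethane
Conditions: BnOH (2.2 equiv), TsOH·H2O (cat.), 110 °C, EtOH distilled off
Reagents that add atoms: benzyl alcohol, OCc1ccccc1
Why: Acid-catalysed transacetalization driven to the dibenzyl acetal by removal of the volatile ethanol.

Step 11
Reactants: 17 2-bromo-1,1-bis(benzyloxy)ethane
Product: 18 1,1-bis(benzyloxy)ethene (ketene dibenzyl acetal)
Conditions: KOtBu, THF, 0 °C to rt; stored over K2CO3
Reagents that add atoms: none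
Why: E2 dehydrobromination of the alpha-bromo acetal by a hindered alkoxide, the standard route to ketene acetals.

Step 12
Reactants: 15 4-benzyloxy-2-pyrone ester; 18 1,1-bis(benzyloxy)ethene
Product: 21 3-(benzyloxy)-4-[(benzyloxy)carbonyl]-5-propylphenyl 2,4-bis(benzyloxy)-6-pentylbenzoate (tetrabenzyl depside), via bridged bicyclic lactone 19 (not isolated), via cyclohexadiene ketal 20 (not isolated)
Conditions: 18 (4 equiv), PhMe, 120 °C, sealed tube
Reagents that add atoms: none
Why: The pyrone diene (C3=C4–C5=C6) of 15 and the electron-rich alkene 18 combine in an inverse-electron-demand (4+2) cycloaddition that is concerted but strongly asynchronous, the nucleophilic CH2 of 18 bonding to pyrone C6 and the acetal carbon to pyrone C3; lactone 19 then ejects CO2 by retro-(4+2) to give diene 20, and 1,2-elimination of benzyl alcohol across the CH2–C(OBn)2 bond aromatizes it, so the sequence is irreversible. The closest known reaction is the conversion of 2-pyrone-5-carboxylates (coumalates) by ketene acetals into 4-alkoxybenzoates with loss of CO2 and alcohol. Ring A is closed intermolecularly in six-membered (4+2) mode with two new C–C bonds (ring A C5–C6 and C3–C4), pyrone C5, C4, C3, C6 becoming ring A C1, C2, C3, C6. The two bridgehead stereocentres of 19 are transient and vanish on aromatization, so no stereocontrol is needed. The one selectivity required is regiochemistry, and the substrate supplies it: C6 is both the beta-carbon of the C5 aryl ester and the vinylogous terminus of the lactone carbonyl, whereas C3 is alpha to the lactone carbonyl and beta to the 4-benzyloxy donor and is not electrophilic. Because that donor lowers the electron demand of the diene, excess 18 is used (it also takes up the released benzyl alcohol) and the temperature is kept below the point where 18 would suffer benzyl migration.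

Step 13
Reactants: 21 tetrabenzyl depside
Product: 22 4-[(2,4-dihydroxy-6-pentylbenzoyl)oxy]-2-hydroxy-6-propylbenzoic acid (target)
Conditions: H2 (1 atm), Pd/C, EtOAc, rt
Reagents that add atoms: none
Why: Catalytic hydrogenolysis cleaves the three aryl benzyl ethers and the benzyl ester in one operation, while the depside aryl ester and the arenes are inert; room temperature avoids decarboxylation of the freed acid.

**Compound list**

1 | divarinol (5-propylbenzene-1,3-diol) | CCCc1cc(O)cc(O)c1 | starting material
2 | 2,4-dihydroxy-6-propylbenzoic acid | CCCc1cc(O)cc(O)c1C(=O)O | intermediate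
3 | benzyl 2,4-dihydroxy-6-propylbenzoate | CCCc1cc(O)cc(O)c1C(=O)OCc1ccccc1 | intermediate
4 | benzyl 4-(allyloxy)-2-hydroxy-6-propylbenzoate | CCCc1cc(OCC=C)cc(O)c1C(=O)OCc1ccccc1 | intermediate
5 | benzyl 4-(allyloxy)-2-(benzyloxy)-6-propylbenzoate | CCCc1cc(OCC=C)cc(OCc2ccccc2)c1C(=O)OCc1ccccc1 | intermediate
6 | benzyl 2-(benzyloxy)-4-hydroxy-6-propylbenzoate | CCCc1cc(O)cc(OCc2ccccc2)c1C(=O)OCc1ccccc1 | intermediate
7 | Meldrum's acid | CC1(C)OC(=O)CC(=O)O1 | starting material
8 | hexanoyl chloride | CCCCCC(=O)Cl | starting material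
9 | 5-(1-hydroxyhexylidene)-2,2-dimethyl-1,3-dioxane-4,6-dione | CCCCCC(O)=C1C(=O)OC(C)(C)OC1=O | intermediate
10 | hexanoylketene (3-oxooct-1-en-1-one) | CCCCCC(=O)C=C=O | intermediate (not isolated)
11 | 3-(benzyloxy)-4-[(benzyloxy)carbonyl]-5-propylphenyl 3-oxooctanoate | CCCCCC(=O)CC(=O)Oc1cc(OCc2ccccc2)c(C(=O)OCc2ccccc2)c(CCC)c1 | intermediate
12 | malonyl dichloride | O=C(Cl)CC(=O)Cl | starting material
13 | 3-(benzyloxy)-4-[(benzyloxy)carbonyl]-5-propylphenyl 2-(3-chloro-3-oxopropanoyl)-3-oxooctanoate (racemic, enolizable) | CCCCCC(=O)C(C(=O)CC(=O)Cl)C(=O)Oc1cc(OCc2ccccc2)c(C(=O)OCc2ccccc2)c(CCC)c1 | intermediate (not isolated)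
14 | 3-(benzyloxy)-4-[(benzyloxy)carbonyl]-5-propylphenyl 4-hydroxy-2-oxo-6-pentyl-2H-pyran-5-carboxylate | CCCCCc1oc(=O)cc(O)c1C(=O)Oc1cc(OCc2ccccc2)c(C(=O)OCc2ccccc2)c(CCC)c1 | intermediate
15 | 3-(benzyloxy)-4-[(benzyloxy)carbonyl]-5-propylphenyl 4-(benzyloxy)-2-oxo-6-pentyl-2H-pyran-5-carboxylate | CCCCCc1oc(=O)cc(OCc2ccccc2)c1C(=O)Oc1cc(OCc2ccccc2)c(C(=O)OCc2ccccc2)c(CCC)c1 | intermediate
16 | 2-bromo-1,1-diethoxyethane | CCOC(CBr)OCC | starting material
17 | 2-bromo-1,1-bis(benzyloxy)ethane | BrCC(OCc1ccccc1)OCc1ccccc1 | intermediate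
18 | 1,1-bis(benzyloxy)ethene | C=C(OCc1ccccc1)OCc1ccccc1 | intermediate
19 | 3-(benzyloxy)-4-[(benzyloxy)carbonyl]-5-propylphenyl 5,8,8-tris(benzyloxy)-3-oxo-1-pentyl-2-oxabicyclo[2.2.2]oct-5-ene-6-carboxylate (racemic; bridgeheads linked by the bicycle) | CCCCCC12CC(OCc3ccccc3)(OCc3ccccc3)C(C(=O)O1)C(OCc1ccccc1)=C2C(=O)Oc1cc(OCc2ccccc2)c(C(=O)OCc2ccccc2)c(CCC)c1 | intermediate (not isolated)
20 | 3-(benzyloxy)-4-[(benzyloxy)carbonyl]-5-propylphenyl 4,4,6-tris(benzyloxy)-2-pentylcyclohexa-1,5-diene-1-carboxylate | CCCCCC1=C(C(=O)Oc2cc(OCc3ccccc3)c(C(=O)OCc3ccccc3)c(CCC)c2)C(OCc2ccccc2)=CC(OCc2ccccc2)(OCc2ccccc2)C1 | intermediate (not isolated)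
21 | 3-(benzyloxy)-4-[(benzyloxy)carbonyl]-5-propylphenyl 2,4-bis(benzyloxy)-6-pentylbenzoate | CCCCCc1cc(OCc2ccccc2)cc(OCc2ccccc2)c1C(=O)Oc1cc(OCc2ccccc2)c(C(=O)OCc2ccccc2)c(CCC)c1 | intermediate
22 | 4-[(2,4-dihydroxy-6-pentylbenzoyl)oxy]-2-hydroxy-6-propylbenzoic acid | CCCCCc1cc(O)cc(O)c1C(=O)Oc1cc(O)c(C(=O)O)c(CCC)c1 | target

**Step count**

Total steps: 13. Longest linear sequence: 10 steps (steps 1, 2, 3, 4, 5, 7, 8, 9, 12, 13).

**Steps most likely to fail**

Step 12. The 4-benzyloxy donor may slow the cycloaddition so much that the ketene acetal is lost to benzyl migration or oligomerization before it adds. The fallback sets out from 6 and comes back at 21; it makes ring A as a protected acid and joins it by classical depside esterification. Commercial olivetol F1 is formylated under Vilsmeier-Haack conditions (POCl3, DMF, aqueous work-up) to 2,4-dihydroxy-6-pentylbenzaldehyde F2. Both hydroxyls are benzylated (BnBr, K2CO3, DMF, 70 °C) to 2,4-bis(benzyloxy)-6-pentylbenzaldehyde F3. Pinnick oxidation (NaClO2, NaH2PO4, 2-methylbut-2-ene, t-BuOH/H2O) should give 2,4-bis(benzyloxy)-6-pentylbenzoic acid F4. Trifluoroacetic anhydride in toluene at rt converts F4 into 2,4-bis(benzyloxy)-6-pentylbenzoic trifluoroacetic anhydride F5, which acylates the only free hydroxyl of 6 to give 21.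

Step 8. The hydroxypyrone product may be acylated again by malonyl dichloride at C3 and O4, or unselective O-acylation and oligomerization may consume the keto ester. The fallback sets out from 11 and comes back at 14; it separates the two bond formations. Soft-enolization C-acylation of 11 with methyl 3-chloro-3-oxopropanoate (MgCl2, pyridine, CH2Cl2, 0 °C) should give 3-(benzyloxy)-4-[(benzyloxy)carbonyl]-5-propylphenyl 2-(3-methoxy-3-oxopropanoyl)-3-oxooctanoate F6. Base-mediated lactonization (DBU, PhMe, 80 °C, 4 Å molecular sieves; then dilute acid) lets the hexanoyl enolate oxygen displace methoxide from the methyl ester and closes the pyrone to 14.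

Step 1. Carboxylation may compete at the ring carbon between the two hydroxyls, and the acid may decarboxylate during work-up. The fallback sets out from 1 and comes back at 5; it brings the carboxyl carbon in as an aldehyde. Vilsmeier-Haack formylation of 1 (POCl3, DMF) should give 2,4-dihydroxy-6-propylbenzaldehyde F7. Selective allylation of the non-chelated 4-hydroxyl (allyl bromide, K2CO3, acetone, rt) gives 4-(allyloxy)-2-hydroxy-6-propylbenzaldehyde F8. Benzylation (BnBr, K2CO3, DMF, 60 °C) gives 4-(allyloxy)-2-(benzyloxy)-6-propylbenzaldehyde F9. Pinnick oxidation gives 4-(allyloxy)-2-(benzyloxy)-6-propylbenzoic acid F10, and BnBr with KHCO3 in DMF esterifies it to 5.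

**Further compounds**

F1 | step 12 | olivetol (5-pentylbenzene-1,3-diol; bought, starting material of the fallback) | CCCCCc1cc(O)cc(O)c1
F2 | step 12 | 2,4-dihydroxy-6-pentylbenzaldehyde | CCCCCc1cc(O)cc(O)c1C=O
F3 | step 12 | 2,4-bis(benzyloxy)-6-pentylbenzaldehyde | CCCCCc1cc(OCc2ccccc2)cc(OCc2ccccc2)c1C=O
F4 | step 12 | 2,4-bis(benzyloxy)-6-pentylbenzoic acid | CCCCCc1cc(OCc2ccccc2)cc(OCc2ccccc2)c1C(=O)O
F5 | step 12 | 2,4-bis(benzyloxy)-6-pentylbenzoic trifluoroacetic anhydride | CCCCCc1cc(OCc2ccccc2)cc(OCc2ccccc2)c1C(=O)OC(=O)C(F)(F)F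
F6 | step 8 | 3-(benzyloxy)-4-[(benzyloxy)carbonyl]-5-propylphenyl 2-(3-methoxy-3-oxopropanoyl)-3-oxooctanoate | CCCCCC(=O)C(C(=O)CC(=O)OC)C(=O)Oc1cc(OCc2ccccc2)c(C(=O)OCc2ccccc2)c(CCC)c1
F7 | step 1 | 2,4-dihydroxy-6-propylbenzaldehyde | CCCc1cc(O)cc(O)c1C=O
F8 | step 1 | 4-(allyloxy)-2-hydroxy-6-propylbenzaldehyde | CCCc1cc(OCC=C)cc(O)c1C=O
F9 | step 1 | 4-(allyloxy)-2-(benzyloxy)-6-propylbenzaldehyde | CCCc1cc(OCC=C)cc(OCc2ccccc2)c1C=O
F10 | step 1 | 4-(allyloxy)-2-(benzyloxy)-6-propylbenzoic acid | CCCc1cc(OCC=C)cc(OCc2ccccc2)c1C(=O)O
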